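**The invariant.** Substrate that has become first product stays in the pair first product plus bis adduct, provided other mono adduct feeds no bis adduct. Each step on the substrate side that uses coupling partner is first order in it, so each is pseudo-first-order in the exposure τ, the integral of partner concentration over time; the homo dimer step uses no partner and stands outside τ.

| setting | eta | gamma | winter | midnight |
|---|---|---|---|---|
| substrate | 0.020 M | 0.020 M | 0.020 M | 0.020 M |
| coupling partner | 0.035 M (fed, over 5.0 d) | 0.097 M (fed, over 5.0 d) | 0.120 M | 0.0400 M (fed, over 5.0 d) |
| remark | run made earlier | run made earlier | everything together at the start |  |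
| time |  |  | 6.0 d | 6.0 d |

- eta (time / d: first product / %, bis adduct / %, substrate / %): 0.208: 0, 0.7, 99.6; 0.625: 2.4, 1.4, 97.2; 1.25: 3.9, 0.6, 90.3; 1.67: 6.3, 0.9, 86.0; 2.50: 9.6, 1.7, 75.2; 3.00: 11.6, 3.4, 67.8; 4.00: 15.3, 6.5, 52.6
- gamma (time / d: first product / %, bis adduct / %, substrate / %): 0.333: 1.7, 1.4, 97.2; 0.500: 1.1, 1.5, 94.5; 0.833: 6.4, 3.1, 88.5; 1.25: 8.8, 1.7, 78.5; 1.67: 11.5, 3.8, 65.6; 3.00: 13.4, 13.6, 38.9; 4.00: 12.3, 21.5, 26.6

(scatter of a reading: 1 percentage point)

- percentages count the substrate that a species holds: one homo dimer counts as two
- on the list of suspects stand: coupling partner + other mono adduct -> bis adduct; 2 coupling partner -> self-condensation product; substrate + coupling partner -> other mono adduct; 2 substrate -> homo dimer; coupling partner + first product -> bis adduct; substrate + coupling partner -> first product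

- which one finishes higher in share of first product in all that became first product or bis adduct ("neither" within 2 percentage points) (winter / midnight / neither)
- share of first product in all that became first product or bis adduct, winter
- share of first product in all that became first product or bis adduct, midnight

**Main step.** With just substrate + partner, the fraction A of substrate left is exp(−kA·τ), and the share s of first product in the pair stays at 100%. Early in gamma, at 1.25 d, the fed exposure gives kA = 0.665 M⁻¹ h⁻¹.

**One more step.** Adding partner + first product → bis adduct, with constant kM, and integrating over τ gives s as a function of A and kM/kA, the selectivity factor. The split between the two mono adducts cancels. The curve runs close to s = A to the power n, where n is the selectivity exponent, ln s over ln A. The last gamma reading gives n = 0.763, and the last eta reading, nearer the start of the curve, gives 0.551.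

**The rest.** Self-condensation uses no substrate, so it should move a flask along this curve, not off it. Late in gamma, the substrate's decay implies partner at 0.0238 M. The feed of 0.0194 M d⁻¹ exceeds the 0.00404 M d⁻¹ taken on the substrate side, so self-condensation takes the difference, as q·B² with q = 1.13 M⁻¹ h⁻¹. Integrating that loss for winter gives τ = ln(1 + q·c·t)/q = 0.111 M·d, so A = 16.9% and s = 25.7%. Midnight's fed exposure lies near gamma's at 4.00 d; scaling ln A by their ratio gives A = 30.3% and s = 40.2%.

**Forecast and result.** The forecast chose midnight, with 32% for winter and 46% for midnight, on the ground that “All selectivity depends only on exposure”; both values stand higher than this reckoning. The flasks give midnight: midnight 44.3%, winter 22.9%.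

    coupling partner + other mono adduct → bis adduct (k = 0.00650 M⁻¹ h⁻¹)
    2 coupling partner → self-condensation product (k = 0.500 M⁻¹ h⁻¹)
    substrate + coupling partner → other mono adduct (k = 0.460 M⁻¹ h⁻¹)
    2 substrate → homo dimer (k = 0.00270 M⁻¹ h⁻¹)
    coupling partner + first product → bis adduct (k = 1.10 M⁻¹ h⁻¹)
    substrate + coupling partner → first product (k = 0.370 M⁻¹ h⁻¹)

**Same curve.** Winter's substrate ended at 13.6%, and n turns that into 21.8%; midnight's ended at 31.5%, which gives 41.4%. A neighbour of midnight charged with 0.016 M of partner ends with 59.1% of its substrate, so n gives 66.9%, and that flask holds a share of 70.3%.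

The readings are calculated for an exercise; noise was put on by code.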